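The α-methylene-γ-lactone (ring O–C16–C15–C1–C14 with exocyclic C17) is left for the end. It is dissected into the O14 hydroxyl and the ethynyl group C15≡C17 on the adjacent C1, both already on the 14-membered carbocycle C1–C14, plus one CO (C16). A single palladium-catalysed cyclocarbonylation exploits this but-3-yn-1-ol motif: it forms C16–O and C15–C16 and closes the lactone ring without touching a stereocentre. Its precursor is macrocycle 32 (free O14–H, ethynyl at C1, PMB on O13, TES on O8, 3E and 6Z alkenes), built from (S)-citronellal (C7–C14) and a C1–C6 phosphonium salt by Wittig coupling and chelation-controlled allenylstannane–aldehyde ring closure.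

Key step: step 24

Remark: cembrane numbering is used (ring C1–C14, C15 α-carbon, C16 carbonyl, C17 methylene) and the target is (1S,3R,4R,6Z,8S,12S,13R,14R). O13 is carried as a PMB ether so that a magnesium chelate and the allene axis favour the same C14 configuration in step 23. The acetal carbon in 5–10 and 26–29 is an inconsequential epimer mixture and is left undefined in the SMILES.

Step 1
Reactants: 1 (S)-citronellal
Product: 3 (2R,3S)-3,7-dimethyl-2-[(phenylamino)oxy]oct-6-en-1-ol, via α-aminooxy aldehyde 2 (not isolated)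
Conditions: PhNO, L-proline (20 mol %), DMSO, rt; then NaBH4, EtOH, 0 °C
Reagents that add atoms: nitrosobenzene, O=Nc1ccccc1
Why: Proline enamine catalysis (α-aminoxylation, an O-selective nitroso aldol reaction) delivers oxygen to the enamine face dictated by L-proline, which should set C13 as R under catalyst control regardless of the C12 methyl centre, and the in situ reduction secures the labile α-oxy aldehyde.

Step 2
Reactants: 3 (2R,3S)-3,7-dimethyl-2-[(phenylamino)oxy]oct-6-en-1-ol
Product: 4 (2R,3S)-3,7-dimethyloct-6-ene-1,2-diol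
Conditions: Zn, AcOH–EtOH, rt
Reagents that add atoms: none
Why: Zinc in acetic acid cleaves the weak N–O bond by dissolving-metal reduction without touching the trisubstituted alkene or either stereocentre.

Step 3
Reactants: 4 (2R,3S)-3,7-dimethyloct-6-ene-1,2-diol
Product: 5 (4R)-2-(4-methoxyphenyl)-4-[(2S)-6-methylhept-5-en-2-yl]-1,3-dioxolane
Conditions: 4-MeOC6H4CH(OMe)2, PPTS (5 mol %), CH2Cl2, rt
Reagents that add atoms: 4-methoxybenzaldehyde dimethyl acetal, COC(OC)c1ccc(OC)cc1
Why: Acid-catalysed transacetalisation of the 1,2-diol gives the five-membered p-methoxybenzylidene acetal, which masks O13 and O14 together and later supplies the PMB ether on O13.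

Step 4
Reactants: 5 (4R)-2-(4-methoxyphenyl)-4-[(2S)-6-methylhept-5-en-2-yl]-1,3-dioxolane
Product: 6 (2E,6S)-6-[(4R)-2-(4-methoxyphenyl)-1,3-dioxolan-4-yl]-2-methylhept-2-en-1-ol
Conditions: SeO2 (0.3 equiv), t-BuOOH (anhydrous, in decane), CH2Cl2, 0 °C → rt
Reagents that add atoms: tert-butyl hydroperoxide, CC(C)(C)OO
Why: Catalytic SeO2 allylic oxidation (ene reaction followed by [2,3]-sigmatropic shift) should functionalise the (E)-methyl group of the trisubstituted alkene selectively and give the (E)-2-methylallylic alcohol with C7 oxidised.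

Step 5
Reactants: 6 (2E,6S)-6-[(4R)-2-(4-methoxyphenyl)-1,3-dioxolan-4-yl]-2-methylhept-2-en-1-ol
Product: 7 [(2R,3R)-3-{(3S)-3-[(4R)-2-(4-methoxyphenyl)-1,3-dioxolan-4-yl]butyl}-2-methyloxiran-2-yl]methanol
Conditions: Ti(OiPr)4 (10 mol %), D-(−)-diethyl tartrate (12 mol %), t-BuOOH, 4 Å MS, CH2Cl2, −20 °C
Reagents that add atoms: tert-butyl hydroperoxide, CC(C)(C)OO
Why: Sharpless asymmetric epoxidation reacts only at the allylic alcohol, and the D-(−)-tartrate catalyst should deliver oxygen by reagent control to the face that gives the (2R,3R)-epoxy alcohol, which fixes the C8 oxygen stereocentre.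

Step 6
Reactants: 7 [(2R,3R)-3-{(3S)-3-[(4R)-2-(4-methoxyphenyl)-1,3-dioxolan-4-yl]butyl}-2-methyloxiran-2-yl]methanol
Product: 8 (2S,6S)-6-[(4R)-2-(4-methoxyphenyl)-1,3-dioxolan-4-yl]-2-methylheptane-1,2-diol
Conditions: LiAlH4, THF, 0 °C → rt
Reagents that add atoms: none
Why: Hydride opens the 2-methyl-2,3-epoxy alcohol by SN2 attack at the less substituted C9, so the C8–O bond is untouched and the tertiary carbinol is obtained as 8S (the descriptor changes, the geometry does not).

Step 7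
Reactants: 8 (2S,6S)-6-[(4R)-2-(4-methoxyphenyl)-1,3-dioxolan-4-yl]-2-methylheptane-1,2-diol
Product: 9 (2S,6S)-6-[(4R)-2-(4-methoxyphenyl)-1,3-dioxolan-4-yl]-2-methylheptane-1,2-diol bis(triethylsilyl) ether
Conditions: Et3SiOTf (2.4 equiv), 2,6-lutidine, CH2Cl2, −78 °C
Reagents that add atoms: triethylsilyl trifluoromethanesulfonate, CC[Si](CC)(CC)OS(=O)(=O)C(F)(F)F
Why: The silyl triflate with a hindered pyridine base silylates both the primary and the tertiary hydroxyl at low temperature, where the acetal is not attacked.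

Step 8
Reactants: 9 (2S,6S)-6-[(4R)-2-(4-methoxyphenyl)-1,3-dioxolan-4-yl]-2-methylheptane-1,2-diol bis(triethylsilyl) ether
Product: 10 (2S,6S)-6-[(4R)-2-(4-methoxyphenyl)-1,3-dioxolan-4-yl]-2-methyl-2-[(triethylsilyl)oxy]heptanal
Conditions: (COCl)2, DMSO, CH2Cl2, −78 → −40 °C; Et3N, −78 → 0 °C
Reagents that add atoms: none
Why: Under Swern conditions the primary triethylsilyl ether is cleaved by the chlorosulfonium reagent and oxidised in the same flask to the C7 aldehyde, while the tertiary silyl ether is too hindered to react and the quaternary α-carbon cannot epimerise.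

Step 9
Reactants: 11 tert-butyl(but-3-yn-1-yloxy)dimethylsilane; 12 oxirane
Product: 15 (3E)-6-{[tert-butyl(dimethyl)silyl]oxy}-4-methylhex-3-en-1-ol, via alkenyldimethylalane 13 (not isolated), via lithium alkenylaluminate 14 (not isolated)
Conditions: Me3Al, Cp2ZrCl2 (25 mol %), CH2Cl2, 0 °C → rt; volatiles removed; n-BuLi, hexane–THF, 0 °C; oxirane, 0 °C → rt
Reagents that add atoms: trimethylaluminium, C[Al](C)C
Why: Zirconium-catalysed Negishi carboalumination adds Me–Al syn and regioselectively across the terminal alkyne, and the derived alkenylaluminate opens oxirane with retention of geometry, so the (E)-C3=C4 alkene and all of C1–C6 are in place.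

Step 10
Reactants: 15 (3E)-6-{[tert-butyl(dimethyl)silyl]oxy}-4-methylhex-3-en-1-ol
Product: 16 (3E)-6-{[tert-butyl(dimethyl)silyl]oxy}-4-methylhex-3-enal
Conditions: Dess–Martin periodinane, pyridine, CH2Cl2, 0 °C
Reagents that add atoms: none
Why: Buffered Dess–Martin oxidation is non-basic and should give the β,γ-unsaturated aldehyde without migration of the alkene into conjugation; the crude aldehyde is used at once.

Step 11
Reactants: 16 (3E)-6-{[tert-butyl(dimethyl)silyl]oxy}-4-methylhex-3-enal; 17 ethynyltrimethylsilane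
Product: 19 rac-(5E)-8-{[tert-butyl(dimethyl)silyl]oxy}-6-methyl-1-(trimethylsilyl)oct-5-en-1-yn-3-ol, via lithium trimethylsilylacetylide 18 (not isolated)
Conditions: n-BuLi, THF, −78 °C; then 16, −78 °C; aq. NH4Cl
Reagents that add atoms: none
Why: 1,2-Addition of the lithium acetylide at −78 °C outruns enolisation and installs C15 and C17; the carbinol is made racemic on purpose because steps 12 and 13 reset C1.

Step 12
Reactants: 19 rac-(5E)-8-{[tert-butyl(dimethyl)silyl]oxy}-6-methyl-1-(trimethylsilyl)oct-5-en-1-yn-3-ol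
Product: 20 (5E)-8-{[tert-butyl(dimethyl)silyl]oxy}-6-methyl-1-(trimethylsilyl)oct-5-en-1-yn-3-one
Conditions: Dess–Martin periodinane, pyridine, CH2Cl2, 0 °C
Reagents that add atoms: none
Why: Dess–Martin oxidation of the propargylic alcohol gives the silyl ynone needed for enantioselective reduction under conditions that do not enolise the C2 methylene.

Step 13
Reactants: 20 (5E)-8-{[tert-butyl(dimethyl)silyl]oxy}-6-methyl-1-(trimethylsilyl)oct-5-en-1-yn-3-one
Product: 21 (3S,5E)-8-{[tert-butyl(dimethyl)silyl]oxy}-6-methyl-1-(trimethylsilyl)oct-5-en-1-yn-3-ol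
Conditions: Ru[(S,S)-TsNCH(Ph)CH(Ph)NH](p-cymene) (2 mol %, base-free amido form of RuCl[(S,S)-TsDPEN](p-cymene)), i-PrOH, rt
Reagents that add atoms: none
Why: Noyori asymmetric transfer hydrogenation of the acetylenic ketone (bifunctional hydride and proton transfer from 2-propanol) with the (S,S)-diamine catalyst distinguishes alkynyl from alkyl and should give the (S)-carbinol at C1 under neutral conditions that leave the β,γ-alkene in place.

Step 14
Reactants: 21 (3S,5E)-8-{[tert-butyl(dimethyl)silyl]oxy}-6-methyl-1-(trimethylsilyl)oct-5-en-1-yn-3-ol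
Product: 22 (3S,5E)-6-methyl-1-(trimethylsilyl)oct-5-en-1-yne-3,8-diol
Conditions: CSA (10 mol %), MeOH, 0 °C
Reagents that add atoms: none
Why: Acid-catalysed methanolysis removes the primary O-silyl ether, whereas the C-silyl alkyne is inert to acid.

Step 15
Reactants: 22 (3S,5E)-6-methyl-1-(trimethylsilyl)oct-5-en-1-yne-3,8-diol
Product: 23 (3S,5E)-8-iodo-6-methyl-1-(trimethylsilyl)oct-5-en-1-yn-3-ol
Conditions: I2 (1.05 equiv), PPh3, imidazole, CH2Cl2, 0 °C
Reagents that add atoms: iodine, II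
Why: In this Appel-type iodination the iodophosphonium reagent activates the unhindered primary hydroxyl much faster than the secondary propargylic one, so one equivalent should give the primary iodide by SN2 displacement.

Step 16
Reactants: 23 (3S,5E)-8-iodo-6-methyl-1-(trimethylsilyl)oct-5-en-1-yn-3-ol
Product: 24 [(3E,6S)-6-hydroxy-3-methyl-8-(trimethylsilyl)oct-3-en-7-yn-1-yl]triphenylphosphonium iodide
Conditions: PPh3, MeCN, 80 °C
Reagents that add atoms: triphenylphosphine, c1ccc(cc1)P(c1ccccc1)c1ccccc1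
Why: SN2 quaternisation of triphenylphosphine by the primary iodide gives the phosphonium salt, and the free secondary hydroxyl does not interfere.

Step 17
Reactants: 24 [(3E,6S)-6-hydroxy-3-methyl-8-(trimethylsilyl)oct-3-en-7-yn-1-yl]triphenylphosphonium iodide; 10 (2S,6S)-6-[(4R)-2-(4-methoxyphenyl)-1,3-dioxolan-4-yl]-2-methyl-2-[(triethylsilyl)oxy]heptanal
Product: 26 (3S,5E,8Z,10S,14S)-14-[(4R)-2-(4-methoxyphenyl)-1,3-dioxolan-4-yl]-6,10-dimethyl-10-[(triethylsilyl)oxy]-1-(trimethylsilyl)pentadeca-5,8-dien-1-yn-3-ol, via ylide alkoxide 25 (not isolated)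
Conditions: 24 (1.3 equiv), NaN(SiMe3)2 (2.6 equiv), THF, −78 → 0 °C; then 10, −78 °C → rt
Reagents that add atoms: none
Why: Two equivalents of base give the alkoxide of the non-stabilised ylide, whose salt-free Wittig reaction with the hindered α-silyloxy aldehyde should proceed under kinetic control through the cis-oxaphosphetane to the (6Z)-alkene, joining C1–C6 to C7–C14 without affecting C8.

Step 18
Reactants: 26 (3S,5E,8Z,10S,14S)-14-[(4R)-2-(4-methoxyphenyl)-1,3-dioxolan-4-yl]-6,10-dimethyl-10-[(triethylsilyl)oxy]-1-(trimethylsilyl)pentadeca-5,8-dien-1-yn-3-ol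
Product: 27 (3S,5E,8Z,10S,14S)-14-[(4R)-2-(4-methoxyphenyl)-1,3-dioxolan-4-yl]-6,10-dimethyl-10-[(triethylsilyl)oxy]pentadeca-5,8-dien-1-yn-3-ol
Conditions: K2CO3, MeOH, rt
Reagents that add atoms: none
Why: Methoxide-mediated protodesilylation frees the terminal alkyne, while the hindered tertiary O–TES ether and the acetal are stable to K2CO3 in methanol.

Step 19
Reactants: 27 (3S,5E,8Z,10S,14S)-14-[(4R)-2-(4-methoxyphenyl)-1,3-dioxolan-4-yl]-6,10-dimethyl-10-[(triethylsilyl)oxy]pentadeca-5,8-dien-1-yn-3-ol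
Product: 28 (3S,5E,8Z,10S,14S)-14-[(4R)-2-(4-methoxyphenyl)-1,3-dioxolan-4-yl]-6,10-dimethyl-10-[(triethylsilyl)oxy]pentadeca-5,8-dien-1-yn-3-yl methanesulfonate
Conditions: MsCl, Et3N, CH2Cl2, −78 °C
Reagents that add atoms: methanesulfonyl chloride, CS(=O)(=O)Cl
Why: Sulfonylation of the only free hydroxyl (via sulfene) activates C1 as a propargylic leaving group without touching the C1 configuration.

Step 20
Reactants: 28 (3S,5E,8Z,10S,14S)-14-[(4R)-2-(4-methoxyphenyl)-1,3-dioxolan-4-yl]-6,10-dimethyl-10-[(triethylsilyl)oxy]pentadeca-5,8-dien-1-yn-3-yl methanesulfonate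
Product: 29 tributyl{(M,5E,8Z,10S,14S)-14-[(4R)-2-(4-methoxyphenyl)-1,3-dioxolan-4-yl]-6,10-dimethyl-10-[(triethylsilyl)oxy]pentadeca-1,2,5,8-tetraen-1-yl}stannane
Conditions: Bu3SnH, LiN(iPr)2, THF, −78 → 0 °C; CuBr·SMe2, −78 °C; then 28, −78 °C
Reagents that add atoms: tributyltin hydride, CCCC[SnH](CCCC)CCCC
Why: The stannylcopper reagent displaces the propargylic mesylate in an anti SN2' fashion, which should transfer the central chirality of C1 (S) into the (M)-axial chirality of the 1-stannylallene C17=C15=C1.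

Step 21
Reactants: 29 tributyl{(M,5E,8Z,10S,14S)-14-[(4R)-2-(4-methoxyphenyl)-1,3-dioxolan-4-yl]-6,10-dimethyl-10-[(triethylsilyl)oxy]pentadeca-1,2,5,8-tetraen-1-yl}stannane
Product: 30 (M,2R,3S,7S,8Z,11E)-2-[(4-methoxyphenyl)methoxy]-3,7,11-trimethyl-16-(tributylstannyl)-7-[(triethylsilyl)oxy]hexadeca-8,11,14,15-tetraen-1-ol
Conditions: (i-Bu)2AlH, CH2Cl2, −78 → 0 °C; aq. KNaC4H4O6 (potassium sodium tartrate)
Reagents that add atoms: none
Why: In this regioselective reductive acetal opening the aluminium hydride coordinates the less hindered O14, the C–O14 bond breaks and hydride adds to the oxocarbenium ion, so PMB stays on O13 and the primary hydroxyl is freed, while the allenylstannane is inert to the reagent at or below 0 °C.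

Step 22
Reactants: 30 (M,2R,3S,7S,8Z,11E)-2-[(4-methoxyphenyl)methoxy]-3,7,11-trimethyl-16-(tributylstannyl)-7-[(triethylsilyl)oxy]hexadeca-8,11,14,15-tetraen-1-ol
Product: 31 (M,2R,3S,7S,8Z,11E)-2-[(4-methoxyphenyl)methoxy]-3,7,11-trimethyl-16-(tributylstannyl)-7-[(triethylsilyl)oxy]hexadeca-8,11,14,15-tetraenal
Conditions: Dess–Martin periodinane, pyridine, CH2Cl2, 0 °C
Reagents that add atoms: none
Why: Buffered Dess–Martin oxidation should give the α-alkoxy aldehyde (C14) without protodestannylation and without epimerisation at C13; the aldehyde is used directly.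

Step 23
Reactants: 31 (M,2R,3S,7S,8Z,11E)-2-[(4-methoxyphenyl)methoxy]-3,7,11-trimethyl-16-(tributylstannyl)-7-[(triethylsilyl)oxy]hexadeca-8,11,14,15-tetraenal
Product: 32 (1S,3E,6Z,8S,12S,13R,14R)-1-ethynyl-13-[(4-methoxyphenyl)methoxy]-4,8,12-trimethyl-8-[(triethylsilyl)oxy]cyclotetradeca-3,6-dien-14-ol (cembrane numbering)
Conditions: MgBr2·OEt2 (5 equiv), CH2Cl2 (0.002 M, slow addition of 31), −20 °C → rt
Reagents that add atoms: none
Why: In this Lewis-acid-promoted intramolecular SE2' addition of the allenylstannane to the aldehyde (closure of the 14-membered ring at C1–C14), C1 should be set as S because the aldehyde enters anti to tin on the (M)-allene, and C14 as R because MgBr2 chelated between the aldehyde oxygen and the PMB oxygen exposes the face that gives the 13,14-syn arrangement (Cram chelate control), which is also the face required by the open antiperiplanar transition state leading to the syn relationship of O14 and C2, while high dilution suppresses oligomers.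

Step 24
Reactants: 32 (1S,3E,6Z,8S,12S,13R,14R)-1-ethynyl-13-[(4-methoxyphenyl)methoxy]-4,8,12-trimethyl-8-[(triethylsilyl)oxy]cyclotetradeca-3,6-dien-14-ol; 33 carbon monoxide
Product: 34 (1S,3E,6Z,8S,12S,13R,14R)-13-[(4-methoxyphenyl)methoxy]-8-[(triethylsilyl)oxy]cembra-3,6,15(17)-trien-16,14-olide (cis-fused α-methylene-γ-lactone on C1/C14)
Conditions: PdCl2 (10 mol %), thiourea (10 mol %), CO (1 atm), acetone, 50 °C
Reagents that add atoms: none
Why: The cycle starts with carbonylation of O14 on divalent palladium to a Pd–C(=O)OR unit; intramolecular syn acylpalladation of the C15≡C17 bond then attaches C16 to C15, and the vinylpalladium at C17 is cleaved by the HCl released in the first event, which regenerates PdCl2 and leaves C17 as =CH2. The nearest precedent is the cyclocarbonylation of simple and ring-fused but-3-yn-1-ols, for instance cis-2-ethynylcycloalkanols, to α-methylene-γ-butyrolactones with the same PdCl2–thiourea system. The lactone ring O–C16–C15–C1–C14 closes in the 5-exo-dig sense, with C17 remaining outside the ring. No stereocentre is formed, and the cis relationship of H1 and H14 set in step 23 is carried into the ring fusion. The step must discriminate between oxygen functions and between π-systems: O14–H is the only unprotected hydroxyl and stands 1,2 to the ethynyl-bearing C1, whereas O13 (PMB) and O8 (TES) are blocked, and the terminal alkyne binds divalent palladium far better than the alkenes at C3=C4 and C6=C7, with thiourea suppressing reduction of the catalyst by CO.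

Step 25
Reactants: 34 (1S,3E,6Z,8S,12S,13R,14R)-13-[(4-methoxyphenyl)methoxy]-8-[(triethylsilyl)oxy]cembra-3,6,15(17)-trien-16,14-olide
Product: 35 (1S,3R,4R,6Z,8S,12S,13R,14R)-3,4-epoxy-13-[(4-methoxyphenyl)methoxy]-8-[(triethylsilyl)oxy]cembra-6,15(17)-dien-16,14-olide
Conditions: D-fructose-derived Shi ketone (1,2:4,5-di-O-isopropylidene-β-D-erythro-2,3-hexodiulo-2,6-pyranose, 0.5 equiv), KHSO5 (as 2KHSO5·KHSO4·K2SO4), K2CO3, Bu4NHSO4, Na2B4O7 buffer, MeCN–CH2(OMe)2–H2O, 0 °C
Reagents that add atoms: potassium peroxymonosulfate, [K+].[O-]S(=O)(=O)OO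
Why: In this Shi epoxidation the chiral dioxirane formed from the ketone and KHSO5 should epoxidise the electron-rich trisubstituted C3=C4 alkene through a spiro transition state to the (3R,4R)-epoxide under catalyst control, while the conjugated C15=C17 alkene is electron-poor and C6=C7 is shielded by the adjacent tertiary O–TES group.

Step 26
Reactants: 35 (1S,3R,4R,6Z,8S,12S,13R,14R)-3,4-epoxy-13-[(4-methoxyphenyl)methoxy]-8-[(triethylsilyl)oxy]cembra-6,15(17)-dien-16,14-olide
Product: 36 (1S,3R,4R,6Z,8S,12S,13R,14R)-3,4-epoxy-13-hydroxy-8-[(triethylsilyl)oxy]cembra-6,15(17)-dien-16,14-olide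
Conditions: DDQ, CH2Cl2–pH 7 phosphate buffer, 0 °C
Reagents that add atoms: none
Why: DDQ oxidises the electron-rich PMB ether by hydride abstraction, and hydrolysis of the resulting oxocarbenium ion in the buffered two-phase medium frees O13–H while epoxide, silyl ether and acrylate stay intact.

Step 27
Reactants: 36 (1S,3R,4R,6Z,8S,12S,13R,14R)-3,4-epoxy-13-hydroxy-8-[(triethylsilyl)oxy]cembra-6,15(17)-dien-16,14-olide
Product: 37 (1S,3R,4R,6Z,8S,12S,13R,14R)-3,4-epoxy-8,13-dihydroxycembra-6,15(17)-dien-16,14-olide (CNP0304380.1)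
Conditions: HF·pyridine, pyridine, THF, 0 °C → rt
Reagents that add atoms: none
Why: Fluoride-mediated cleavage of the tertiary Si–O bond with pyridine-buffered HF·pyridine removes the last protecting group under conditions mild enough for the epoxide and the α-methylene lactone.

Compound list
1 | (S)-citronellal, (3S)-3,7-dimethyloct-6-enal | O=CC[C@@H](C)CCC=C(C)C | starting material
2 | (2R,3S)-3,7-dimethyl-2-[(phenylamino)oxy]oct-6-enal | O=C[C@H](ONc1ccccc1)[C@@H](C)CCC=C(C)C | intermediate (not isolated)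
3 | (2R,3S)-3,7-dimethyl-2-[(phenylamino)oxy]oct-6-en-1-ol | OC[C@H](ONc1ccccc1)[C@@H](C)CCC=C(C)C | intermediate
4 | (2R,3S)-3,7-dimethyloct-6-ene-1,2-diol | OC[C@H](O)[C@@H](C)CCC=C(C)C | intermediate
5 | (4R)-2-(4-methoxyphenyl)-4-[(2S)-6-methylhept-5-en-2-yl]-1,3-dioxolane | COc1ccc(cc1)C1OC[C@H](O1)[C@@H](C)CCC=C(C)C | intermediate
6 | (2E,6S)-6-[(4R)-2-(4-methoxyphenyl)-1,3-dioxolan-4-yl]-2-methylhept-2-en-1-ol | COc1ccc(cc1)C1OC[C@H](O1)[C@@H](C)CC/C=C(\C)CO | intermediate
7 | [(2R,3R)-3-{(3S)-3-[(4R)-2-(4-methoxyphenyl)-1,3-dioxolan-4-yl]butyl}-2-methyloxiran-2-yl]methanol | COc1ccc(cc1)C1OC[C@H](O1)[C@@H](C)CC[C@H]1O[C@]1(C)CO | intermediate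
8 | (2S,6S)-6-[(4R)-2-(4-methoxyphenyl)-1,3-dioxolan-4-yl]-2-methylheptane-1,2-diol | COc1ccc(cc1)C1OC[C@H](O1)[C@@H](C)CCC[C@](C)(O)CO | intermediate
9 | bis(triethylsilyl) ether of 8 | COc1ccc(cc1)C1OC[C@H](O1)[C@@H](C)CCC[C@](C)(O[Si](CC)(CC)CC)CO[Si](CC)(CC)CC | intermediate
10 | (2S,6S)-6-[(4R)-2-(4-methoxyphenyl)-1,3-dioxolan-4-yl]-2-methyl-2-[(triethylsilyl)oxy]heptanal (C7–C14 aldehyde) | COc1ccc(cc1)C1OC[C@H](O1)[C@@H](C)CCC[C@](C)(O[Si](CC)(CC)CC)C=O | intermediate
11 | tert-butyl(but-3-yn-1-yloxy)dimethylsilane | C#CCCO[Si](C)(C)C(C)(C)C | starting material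
12 | oxirane (ethylene oxide) | C1CO1 | starting material
13 | [(1E)-4-{[tert-butyl(dimethyl)silyl]oxy}-2-methylbut-1-en-1-yl]dimethylaluminium | C[Al](C)/C=C(\C)CCO[Si](C)(C)C(C)(C)C | intermediate (not isolated)
14 | lithium butyl[(1E)-4-{[tert-butyl(dimethyl)silyl]oxy}-2-methylbut-1-en-1-yl]dimethylaluminate | [Li+].CCCC[Al-](C)(C)/C=C(\C)CCO[Si](C)(C)C(C)(C)C | intermediate (not isolated)
15 | (3E)-6-{[tert-butyl(dimethyl)silyl]oxy}-4-methylhex-3-en-1-ol | OCC/C=C(\C)CCO[Si](C)(C)C(C)(C)C | intermediate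
16 | (3E)-6-{[tert-butyl(dimethyl)silyl]oxy}-4-methylhex-3-enal | O=CC/C=C(\C)CCO[Si](C)(C)C(C)(C)C | intermediate
17 | ethynyltrimethylsilane | C#C[Si](C)(C)C | starting material
18 | lithium (trimethylsilyl)acetylide | [Li]C#C[Si](C)(C)C | intermediate (not isolated)
19 | rac-(5E)-8-{[tert-butyl(dimethyl)silyl]oxy}-6-methyl-1-(trimethylsilyl)oct-5-en-1-yn-3-ol | C[Si](C)(C)C#CC(O)C/C=C(\C)CCO[Si](C)(C)C(C)(C)C | intermediate
20 | (5E)-8-{[tert-butyl(dimethyl)silyl]oxy}-6-methyl-1-(trimethylsilyl)oct-5-en-1-yn-3-one | C[Si](C)(C)C#CC(=O)C/C=C(\C)CCO[Si](C)(C)C(C)(C)C | intermediate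
21 | (3S,5E)-8-{[tert-butyl(dimethyl)silyl]oxy}-6-methyl-1-(trimethylsilyl)oct-5-en-1-yn-3-ol | C[Si](C)(C)C#C[C@@H](O)C/C=C(\C)CCO[Si](C)(C)C(C)(C)C | intermediate
22 | (3S,5E)-6-methyl-1-(trimethylsilyl)oct-5-en-1-yne-3,8-diol | C[Si](C)(C)C#C[C@@H](O)C/C=C(\C)CCO | intermediate
23 | (3S,5E)-8-iodo-6-methyl-1-(trimethylsilyl)oct-5-en-1-yn-3-ol | C[Si](C)(C)C#C[C@@H](O)C/C=C(\C)CCI | intermediate
24 | [(3E,6S)-6-hydroxy-3-methyl-8-(trimethylsilyl)oct-3-en-7-yn-1-yl]triphenylphosphonium iodide (C1–C6 salt) | C[Si](C)(C)C#C[C@@H](O)C/C=C(\C)CC[P+](c1ccccc1)(c1ccccc1)c1ccccc1.[I-] | intermediate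
25 | sodium alkoxide of the ylide from 24 | [Na+].C[Si](C)(C)C#C[C@@H]([O-])C/C=C(\C)CC=P(c1ccccc1)(c1ccccc1)c1ccccc1 | intermediate (not isolated)
26 | (3S,5E,8Z,10S,14S)-14-[(4R)-2-(4-methoxyphenyl)-1,3-dioxolan-4-yl]-6,10-dimethyl-10-[(triethylsilyl)oxy]-1-(trimethylsilyl)pentadeca-5,8-dien-1-yn-3-ol | COc1ccc(cc1)C1OC[C@H](O1)[C@@H](C)CCC[C@](C)(O[Si](CC)(CC)CC)/C=C\C/C(C)=C/C[C@H](O)C#C[Si](C)(C)C | intermediate
27 | (3S,5E,8Z,10S,14S)-14-[(4R)-2-(4-methoxyphenyl)-1,3-dioxolan-4-yl]-6,10-dimethyl-10-[(triethylsilyl)oxy]pentadeca-5,8-dien-1-yn-3-ol | COc1ccc(cc1)C1OC[C@H](O1)[C@@H](C)CCC[C@](C)(O[Si](CC)(CC)CC)/C=C\C/C(C)=C/C[C@H](O)C#C | intermediate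
28 | methanesulfonate of 27 at O1 | COc1ccc(cc1)C1OC[C@H](O1)[C@@H](C)CCC[C@](C)(O[Si](CC)(CC)CC)/C=C\C/C(C)=C/C[C@H](OS(C)(=O)=O)C#C | intermediate
29 | tributyl{(M,5E,8Z,10S,14S)-14-[(4R)-2-(4-methoxyphenyl)-1,3-dioxolan-4-yl]-6,10-dimethyl-10-[(triethylsilyl)oxy]pentadeca-1,2,5,8-tetraen-1-yl}stannane | COc1ccc(cc1)C1OC[C@H](O1)[C@@H](C)CCC[C@](C)(O[Si](CC)(CC)CC)/C=C\C/C(C)=C/CC([H])=[C@]=C([H])[Sn](CCCC)(CCCC)CCCC | intermediate
30 | (M,2R,3S,7S,8Z,11E)-2-[(4-methoxyphenyl)methoxy]-3,7,11-trimethyl-16-(tributylstannyl)-7-[(triethylsilyl)oxy]hexadeca-8,11,14,15-tetraen-1-ol | OC[C@H](OCc1ccc(OC)cc1)[C@@H](C)CCC[C@](C)(O[Si](CC)(CC)CC)/C=C\C/C(C)=C/CC([H])=[C@]=C([H])[Sn](CCCC)(CCCC)CCCC | intermediate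
31 | (M,2R,3S,7S,8Z,11E)-2-[(4-methoxyphenyl)methoxy]-3,7,11-trimethyl-16-(tributylstannyl)-7-[(triethylsilyl)oxy]hexadeca-8,11,14,15-tetraenal | O=C[C@H](OCc1ccc(OC)cc1)[C@@H](C)CCC[C@](C)(O[Si](CC)(CC)CC)/C=C\C/C(C)=C/CC([H])=[C@]=C([H])[Sn](CCCC)(CCCC)CCCC | intermediate
32 | (1S,3E,6Z,8S,12S,13R,14R)-1-ethynyl-13-[(4-methoxyphenyl)methoxy]-4,8,12-trimethyl-8-[(triethylsilyl)oxy]cyclotetradeca-3,6-dien-14-ol (cembrane numbering) | O[C@H]1[C@H](OCc2ccc(OC)cc2)[C@@H](C)CCC[C@](C)(O[Si](CC)(CC)CC)/C=C\C/C(C)=C/C[C@H]1C#C | intermediate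
33 | carbon monoxide | [C-]#[O+] | starting material
34 | (1S,3E,6Z,8S,12S,13R,14R)-13-[(4-methoxyphenyl)methoxy]-8-[(triethylsilyl)oxy]cembra-3,6,15(17)-trien-16,14-olide | C=C1C(=O)O[C@H]2[C@H](OCc3ccc(OC)cc3)[C@@H](C)CCC[C@](C)(O[Si](CC)(CC)CC)/C=C\C/C(C)=C/C[C@@H]12 | intermediate
35 | (1S,3R,4R,6Z,8S,12S,13R,14R)-3,4-epoxy-13-[(4-methoxyphenyl)methoxy]-8-[(triethylsilyl)oxy]cembra-6,15(17)-dien-16,14-olide | C=C1C(=O)O[C@H]2[C@H](OCc3ccc(OC)cc3)[C@@H](C)CCC[C@](C)(O[Si](CC)(CC)CC)/C=C\C[C@@]3(C)O[C@@H]3C[C@@H]12 | intermediate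
36 | (1S,3R,4R,6Z,8S,12S,13R,14R)-3,4-epoxy-13-hydroxy-8-[(triethylsilyl)oxy]cembra-6,15(17)-dien-16,14-olide | C=C1C(=O)O[C@H]2[C@H](O)[C@@H](C)CCC[C@](C)(O[Si](CC)(CC)CC)/C=C\C[C@@]3(C)O[C@@H]3C[C@@H]12 | intermediate
37 | (1S,3R,4R,6Z,8S,12S,13R,14R)-3,4-epoxy-8,13-dihydroxycembra-6,15(17)-dien-16,14-olide (CNP0304380.1) | C=C1C(=O)O[C@H]2[C@H](O)[C@@H](C)CCC[C@](C)(O)/C=C\C[C@@]3(C)O[C@@H]3C[C@@H]12 | target

Total step count: 27 (steps 1–8 for the C7–C14 aldehyde 10, steps 9–16 for the C1–C6 salt 24, steps 17–27 after their union).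
Longest linear sequence: 19 steps (steps 1–8 followed by 17–27; the branch 9–16 followed by 17–27 is equally long).

Steps most likely to fail

Step 23. Closure in dilute solution may be outrun by intermolecular addition or protodestannylation, and if the magnesium chelate does not form, the aldehyde may be attacked on its other face. The fallback sets out from aldehyde 31. The ring is closed with BF3·OEt2 in CH2Cl2 at −78 °C under high dilution, the Lewis acid for which allenylstannane–aldehyde macrocyclisations are established. C1 is still fixed by the allene axis, so the only stereochemical variable is C14. Any (1S,13R,14S)-alcohol, the C14 epimer F1, is separated and inverted by Mitsunobu esterification (4-nitrobenzoic acid, PPh3, diisopropyl azodicarboxylate, toluene, 0 °C → rt) to the (14R)-4-nitrobenzoate F2. Methanolysis of the ester (K2CO3, MeOH) comes back to the route at 32.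

Step 24. Divalent palladium may be reduced by CO before the cycle turns over, or the HCl carried through the cycle may ionise the tertiary allylic silyl ether or shift the skipped diene. The fallback sets out from 32 and builds the lactone from other bonds with known chemistry. Dicyclohexylborane (THF, 0 °C; then NaBO3·4H2O) hydroborates only the terminal alkyne, and the resulting aldehyde closes onto O14 as the lactol F3. Oxidation (TEMPO, PhI(OAc)2, CH2Cl2) gives the saturated cis-fused γ-lactone F4. Enolisation (LiN(iPr)2, THF, −78 °C) and dimethyl(methylidene)ammonium iodide give the α-(dimethylaminomethyl) lactone F5. N-methylation (MeI) and elimination (NaHCO3) come back to the route at 34.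

Step 25. The conformation of the 14-membered ring may expose the other face of C3=C4 and override the catalyst, or the dioxirane may also attack C6=C7. The fallback sets out from 34. N-bromosuccinimide in THF–H2O at 0 °C adds Br to C3 and water to the more substituted C4 in an anti sense to give the bromohydrin F6. Cs2CO3 in MeCN then closes the epoxide by backside displacement of bromide, so the oxygen ends on the face opposite to the one the electrophile attacked. Where the ring's own facial bias is the cause of failure, this inversion of sense comes back to the route at 35.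

Further compounds
F1 | step 23 | (1S,3E,6Z,8S,12S,13R,14S)-1-ethynyl-13-[(4-methoxyphenyl)methoxy]-4,8,12-trimethyl-8-[(triethylsilyl)oxy]cyclotetradeca-3,6-dien-14-ol (C14 epimer of 32) | O[C@@H]1[C@H](OCc2ccc(OC)cc2)[C@@H](C)CCC[C@](C)(O[Si](CC)(CC)CC)/C=C\C/C(C)=C/C[C@H]1C#C
F2 | step 23 | 4-nitrobenzoate of 32 at O14 (14R) | O=C(O[C@H]1[C@H](OCc2ccc(OC)cc2)[C@@H](C)CCC[C@](C)(O[Si](CC)(CC)CC)/C=C\C/C(C)=C/C[C@H]1C#C)c1ccc(cc1)[N+](=O)[O-]
F3 | step 24 | cis-fused γ-lactol on C1/C14 (anomer mixture) | C1C(O)O[C@H]2[C@H](OCc3ccc(OC)cc3)[C@@H](C)CCC[C@](C)(O[Si](CC)(CC)CC)/C=C\C/C(C)=C/C[C@@H]12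
F4 | step 24 | saturated cis-fused γ-lactone on C1/C14 (34 without the exocyclic methylene) | C1C(=O)O[C@H]2[C@H](OCc3ccc(OC)cc3)[C@@H](C)CCC[C@](C)(O[Si](CC)(CC)CC)/C=C\C/C(C)=C/C[C@@H]12
F5 | step 24 | α-(dimethylaminomethyl) derivative of lactone F4 (α-epimer mixture) | CN(C)CC1C(=O)O[C@H]2[C@H](OCc3ccc(OC)cc3)[C@@H](C)CCC[C@](C)(O[Si](CC)(CC)CC)/C=C\C/C(C)=C/C[C@@H]12
F6 | step 25 | (3S,4R)-3-bromo-4-hydroxy-3,4-dihydro derivative of 34 | C=C1C(=O)O[C@H]2[C@H](OCc3ccc(OC)cc3)[C@@H](C)CCC[C@](C)(O[Si](CC)(CC)CC)/C=C\C[C@@](C)(O)[C@@H](Br)C[C@@H]12
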